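1. Amounts first: the flask holds starting material at 0.50 M with 3.00 equiv of reagent in the second phase, and I read it at 20 min.

| flask | starting material | reagent in the second phase | remark | time | volume of the second phase over the first |
|---|---|---|---|---|---|
| beta | 0.50 M | 3 equiv | the very flask that is asked about, followed so far |  |  |
| epsilon | 0.50 M | 2 equiv | run made earlier |  |  |
| flask | 0.50 M | 3.00 equiv |  | 20 min | 2.0 |

beta run (percent of the starting material charged)

| time / s | target / % | starting material / % |
|---|---|---|
| 10.0 | 1.3 | 98.6 |
| 15.0 | 1.1 | 99.2 |
| 25.0 | 2.8 | 97.5 |
| 50.0 | 6.9 | 91.8 |
| 90.0 | 9.9 | 85.3 |

epsilon run (percent of the starting material charged)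

| time / min | target / % | starting material / % |
|---|---|---|
| 4.00 | 9.6 | 74.5 |
| 8.00 | 7.9 | 57.9 |
| 12.0 | 6.2 | 48.7 |
| 15.0 | 6.6 | 42.0 |
| 20.0 | 4.9 | 34.6 |

(scatter of a reading: 0.5 percentage points)

- in the second phase: reagent in the second phase; everything else is in the first
- charges count per volume of the first phase; a concentration in a rate is the amount of a species over the volume of its own phase; every rate counts per litre of the first phase
- the analysis behind the earlier runs scatters by 0.5 percentage points, standard deviation
- the earlier runs hold the two phases in the same ratio of volumes as the flask asked about

* target at 20 min, in percent of the starting material charged
* part of the starting material charged that has reacted at 20 min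

2. I replace the bending curve of starting material by its mean: the logarithm of charged over left, divided by the time. The epsilon run gives 0.0531 /min over 20.0 min.

3. The early constants of these two runs, read as pseudo-first-order, go with the equivalents. The beta run gives 0.106 /min up to 90.0 s, and the epsilon run, scaled by the equivalents, gives 0.110 /min up to 4.00 min.

4. So I scale the mean of the epsilon run in the same way and take 0.0796 /min as the flask's mean first-order constant of starting material over 20 min.

5. The error: at 8.00 min the epsilon mean leaves 65.4% but the reading is 57.9%. The mean runs high mid-curve and fits at its own end time, which is the asked time.

6. First rung: the epsilon run ends with a reading of c(target)/c(starting material) of 0.142. I assume that lost starting material passes through target and that target's loss ignores reagent, so target lives 2.67 min.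

7. Next rung: by my estimate starting material lives 12.6 min, longer than target, so target follows it (quasi-steady state). Last rung: the time asked, longer still.

8. My reckoning leaves 20.4%, so 79.6% has reacted, and target is 4.34%.

9. The forecast says 80% reacted and 3% target: “Target then tracks starting material at about 0.14 of it”. My target is higher than the forecast's, as I let that ratio grow with the reagent.

The flask gives 77.0% reacted and 4.65% target.

    reagent in the reaction phase ⇌ reagent in the second phase, rate k1*([reagent in the reaction phase] - [reagent in the second phase]/K1) per volume of the first phase (partition coefficient = 1.79, kL = 0.0125 /s)
    starting material + reagent in the reaction phase ⇌ target (K = 0.880 /M, k = 0.0260 /M/s)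
    starting material + target → side product (k = 0.00657 /M/s)
    target → over-reaction product (k = 0.00381 /s)

Up to 20 min, the step of starting material with target to side product turned over 16.9% of the starting material charged. With 23.0% left, this flask's own mean constant is 0.0735 /min, against 0.0796 /min. For the same flask read at 8.0 min, 0.0796 /min gives 52.9% starting material, and that flask holds 47.8%.

The earlier runs and the new flask come from a simulation for an exercise, noise included.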